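## The problem

The target (34) is a cembranolide, and cembrane numbering is used throughout. A 14-membered carbocycle (C1–C14) carries a trans-fused α-methylene γ-lactone across C1/C14 (C15, C16, exocyclic C17), an acetate at C13, an E-trisubstituted C11=C12 olefin, a trans-trisubstituted C3–C4 epoxide, an exocyclic C8=C19 methylene and a secondary allylic hydroperoxide at C7.

Six stereocentres must be set. C14, C1 and C13 are contiguous, so C14 can control C1 (anti addition to a butenolide) and C13 (addition to a C13 aldehyde anti to the C14–O bond). C3 and C4 are insulated from this triad by the C2 methylene and need reagent control. C7 lies across the ring and can only be governed by the conformation of the macrocycle.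

The ring holds three positions of like substitution (C3, C7, C11), so the epoxide cannot be placed by a late, unselective oxidation of a triene. The hydroperoxide, the α-methylene lactone (a Michael acceptor and a partner for zerovalent nickel), the acid-labile epoxide and the allylic acetate dictate the order of events: epoxide early and handled only under neutral or basic conditions, methylene and acetate after ring closure, hydroperoxide last.

The feature that permits the ring closure is C13 itself. It is an allylic carbinol flanked by the lactone CH–O carbon C14 and by the methyl-bearing olefin carbon C12. This is the pattern formed when an aldehyde (C13) adds reductively to a methyl-capped alkyne (C11≡C12) with syn delivery of carbon and hydrogen.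

## Retrosynthesis

**C7–O.** The C7–O bond is cut first, with return of the C8=C19 double bond to C7=C8, which leads to the epoxy diene acetate 33. The forward reaction is a Schenck ene reaction of singlet oxygen. Carrying a C7 oxygen through the route is rejected because none of the earlier reagents (Grignard reagents, zerovalent nickel, silane, enolates) tolerates an O–O bond. The precursor has one stereocentre fewer and has lost the most fragile group. The step must select C7=C8 over C11=C12 and the enoate, abstract hydrogen from C19, and attack the face that gives 7S.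

**C15=C17 and the acetate.** Cutting the C15–C17 bond and the acetyl C–O bond takes 33 back through alcohol 32, methylene lactone 31 and Mannich base 29 to the macrocyclic silyl ether 28. Both groups are placed after ring closure: an α-methylene lactone would be consumed by nickel/silane and by Grignard reagents, and an acetate would not survive enolate formation. The forward steps need only a regioselective lactone enolization and a desilylation that spares the epoxide.

**C12–C13 (key cut).** Opening 28 at C12–C13 gives the seco ynal 27. Neighbouring cuts are weaker: olefin metathesis at C11=C12 offers no geometric control for a trisubstituted olefin and would compete with C7=C8, and closure at C4–C5 would require an organometallic terminus beside a lactone. The chosen cut removes the ring, the C13 stereocentre, the olefin geometry and the C12 methyl branch in one step. The forward reaction must give endo regiochemistry at the alkyne, syn addition, and attack anti to the C14–O bond.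

**C4–C5 and C3–O.** Ynal 27 comes from alcohol 26 and silyl ether 25, whose epoxide is opened to chlorohydrin 24. Chlorohydrin 24 is cut at C4–C5 into the chloro methyl ketone 14 and Grignard reagent 23 (from bromide 22). Epoxidation of a C3=C4 olefin is rejected because no reagent distinguishes it from C7=C8. The cut splits the chain into two halves of similar size. The addition must follow the Cornforth model at C4 and then displace chloride with inversion at C3.

**Lactone half.** Ketone 14 is traced through chlorohydrin 13 and chloro aldehyde 12 (C4–methyl bond, C3–Cl bond) to aldehyde 11 and acetal 10. Cutting C1–C2 gives butenolide 6 and bromo acetal 7 (as Grignard reagent 8). Butenolide 6 derives from D-glutamic acid (1) through 2, 3 and 4. An acetal-bearing nucleophile is preferred to an allyl group because it delivers C4 at the aldehyde oxidation level and saves a hydroboration–oxidation pair. C14 must relay to C1, and the catalyst must set C3.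

**Enyne half.** Bromide 22 comes from alcohol 21. Cutting the C8–C19 and C6–C7 bonds (methylalumination via alane 20, then ethylene oxide) leads to hepta-1,5-diyne 19. Diyne 19 is made from silyl diyne 18 by a C9–C10 cut into 1-(trimethylsilyl)propyne 15 (as 17) and 1-bromobut-2-yne 16. A cyclopropylcarbinyl-to-homoallyl rearrangement would be shorter but gives only modest geometric control. The carbometalation fixes the 7E olefin mechanistically.

## Roads not taken

**Alternative 1:** The cut is made at C1–C2 and C15–C17 on the butenolide. A vinyl cuprate adds to C1 of the trityl butenolide A1, and the enolate is trapped at C15 by formaldehyde to give the all-trans lactone A2.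
- Merits: one operation sets C1 and C15 from C14 and installs C17 early, which would make the two late methylenation steps of the chosen plan unnecessary. In that respect it is better.
- Weak points: the β-hydroxymethyl lactone must be protected and carried through every basic step, and any β-elimination would release the methylene lactone before the organometallic and nickel steps. The vinyl group places unsaturation at C2=C3, not where the epoxide needs it, so C3/C4 would still have to be built by other means. Trityl removal needs acid that the epoxide does not tolerate. The idea also says nothing about ring closure.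
- Comparison: the chosen plan keeps the same C14-to-C1 relay (step 5) and delivers C2–C4 at the correct oxidation level. It pays for this with two robust late steps (19, 20).

**Alternative 2:** The cut is at C4–C5 and C3–O, as in the chosen plan, but on different halves. Grignard reagent 23 adds to the chloro ketone A3, which already carries the C13 propynyl carbinol, and epoxide closure gives the epoxy diyne A4.
- Merits: C13 is set early in a simple acyclic addition. The ring would then be closed at C11–C12 by alkyne metathesis, arguably a more dependable closure for a 14-membered ring than a reductive coupling and one that does not depend on C13 control in the macrocyclic transition state. In reliability this road is at least as good.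
- Weak points: the cycloalkyne lacks the C12 methyl group. Hydroxyl-directed trans-hydrostannation and methylation must follow, with a protecting-group exchange and stoichiometric tin, so three to five steps replace one.
- Comparison: the chosen plan sets step economy against this, since ring, C13, olefin geometry and methyl branch arise in step 18. It keeps this road as the fallback from 27.

**Alternative 3:** Nothing is cut in the skeleton. An engineered cytochrome P450 monooxygenase transfers one oxygen atom to C3=C4 of the macrocyclic triene A5 and gives the epoxy diene acetate A6, which is identical with 33.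
- Merits: the carbon chain could be assembled by plain olefin chemistry, and the chlorination, methyl addition, oxidation and closure steps (7–9, 15) would disappear. If a selective enzyme existed, this would be the shortest road.
- Weak points: the enzyme must distinguish C3=C4 from C7=C8 and C11=C12 and choose one face, on a lipophilic non-natural substrate. Such a catalyst would first have to be found, and chemical epoxidants offer no backup because C3=C4 and C7=C8 are electronically alike.
- Comparison: the chosen plan is longer but fixes C3 and C4 by reagent-controlled chlorination and an addition with a known stereochemical model.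

Key step: step 18

## Route

Remark on the chemistry: in step 7 the (2S,5S) antipode of 2,5-diphenylpyrrolidine is assumed to deliver the 3R chloride (chlorine entering the enamine face remote from the flanking phenyl group). If the sense is the opposite, the (2R,5R) antipode is used and nothing else changes.

Step 1
Reactants: 1 D-glutamic acid
Product: 2 (R)-5-oxotetrahydrofuran-2-carboxylic acid
Conditions: NaNO2, aq. HCl, 0 °C → rt
Reagents that add atoms: none
Why: Diazotization with participation of the α-carboxylate and capture by the γ-carboxyl group proceeds by double inversion, so the future C14 is retained as R.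

Step 2
Reactants: 2 (R)-5-oxotetrahydrofuran-2-carboxylic acid
Product: 3 (R)-5-(hydroxymethyl)dihydrofuran-2(3H)-one
Conditions: BH3·SMe2, THF, 0 °C → rt; MeOH quench
Reagents that add atoms: none
Why: Borane reduces a carboxylic acid much faster than a lactone, so the acid is reduced chemoselectively.

Step 3
Reactants: 3 (R)-5-(hydroxymethyl)dihydrofuran-2(3H)-one
Product: 4 (R)-5-[(tert-butyldiphenylsilyloxy)methyl]dihydrofuran-2(3H)-one
Conditions: TBDPSCl, imidazole, CH2Cl2, rt
Reagents that add atoms: tert-butylchlorodiphenylsilane CC(C)(C)[Si](Cl)(c1ccccc1)c1ccccc1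
Why: Silylation of the primary alcohol; the bulky silyl ether survives the later aqueous acid and organometallic steps and directs the conjugate addition.

Step 4
Reactants: 4 (R)-5-[(tert-butyldiphenylsilyloxy)methyl]dihydrofuran-2(3H)-one
Product: 6 (R)-5-[(tert-butyldiphenylsilyloxy)methyl]furan-2(5H)-one, via selenide 5 (not isolated)
Conditions: LDA, THF, −78 °C; PhSeBr; then H2O2, pyridine, CH2Cl2, 0 °C
Reagents that add atoms: none
Why: α-Selenenylation of the lactone lithium enolate and selenoxide syn-elimination introduce the C15=C1 double bond; C14 is untouched because the butenolide forms only after the base is consumed.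

Step 5
Reactants: 6 (R)-5-[(tert-butyldiphenylsilyloxy)methyl]furan-2(5H)-one; 7 2-(2-bromoethyl)-1,3-dioxolane
Product: 10 (4R,5R)-5-[(tert-butyldiphenylsilyloxy)methyl]-4-[2-(1,3-dioxolan-2-yl)ethyl]dihydrofuran-2(3H)-one, via Grignard reagent 8 (not isolated), via silyl ketene acetal 9 (not isolated)
Conditions: Mg, THF, ≤ 25 °C (7 → 8); CuBr·SMe2 (cat.), TMSCl, THF, −78 °C; aq. NH4Cl
Reagents that add atoms: none
Why: Copper-catalysed, TMSCl-accelerated conjugate addition of a Grignard reagent forms C1–C2; the nucleophile enters anti to the C14 silyloxymethyl group, so C14 sets C1 (trans lactone).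

Step 6
Reactants: 10 (4R,5R)-5-[(tert-butyldiphenylsilyloxy)methyl]-4-[2-(1,3-dioxolan-2-yl)ethyl]dihydrofuran-2(3H)-one
Product: 11 3-[(2R,3R)-2-[(tert-butyldiphenylsilyloxy)methyl]-5-oxotetrahydrofuran-3-yl]propanal
Conditions: 1 M aq. HCl, THF, rt
Reagents that add atoms: water O
Why: Acetal hydrolysis frees the C4 aldehyde; the lactone and the tert-butyldiphenylsilyl ether are stable to dilute aqueous acid.

Step 7
Reactants: 11 3-[(2R,3R)-2-[(tert-butyldiphenylsilyloxy)methyl]-5-oxotetrahydrofuran-3-yl]propanal
Product: 12 (2R)-2-chloro-3-[(2R,3S)-2-[(tert-butyldiphenylsilyloxy)methyl]-5-oxotetrahydrofuran-3-yl]propanal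
Conditions: NCS, (2S,5S)-2,5-diphenylpyrrolidine (cat.), CH2Cl2, 0 °C → rt
Reagents that add atoms: N-chlorosuccinimide O=C1CCC(=O)N1Cl
Why: Enamine-mediated organocatalytic α-chlorination of an aldehyde; the C2-symmetric amine shields one enamine face and sets C3 (3R) under catalyst control, the remote C1/C14 centres having little influence; the labile product is used at once.

Step 8
Reactants: 12 (2R)-2-chloro-3-[(2R,3S)-2-[(tert-butyldiphenylsilyloxy)methyl]-5-oxotetrahydrofuran-3-yl]propanal
Product: 13 (3R)-3-chloro-4-[(2R,3S)-2-[(tert-butyldiphenylsilyloxy)methyl]-5-oxotetrahydrofuran-3-yl]butan-2-ol (carbinol epimers)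
Conditions: MeMgBr, THF, −78 °C
Reagents that add atoms: methylmagnesium bromide C[Mg]Br
Why: Grignard addition to the highly electrophilic α-chloro aldehyde is much faster than attack on the lactone at low temperature; the carbinol configuration is irrelevant because it is oxidized in step 9.

Step 9
Reactants: 13 (3R)-3-chloro-4-[(2R,3S)-2-[(tert-butyldiphenylsilyloxy)methyl]-5-oxotetrahydrofuran-3-yl]butan-2-ol
Product: 14 (3R)-3-chloro-4-[(2R,3S)-2-[(tert-butyldiphenylsilyloxy)methyl]-5-oxotetrahydrofuran-3-yl]butan-2-one
Conditions: Dess–Martin periodinane, NaHCO3, CH2Cl2, 0 °C → rt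
Reagents that add atoms: none
Why: Buffered, non-basic Dess–Martin oxidation gives the chloro methyl ketone without enolizing the C3 stereocentre.

Step 10
Reactants: 15 1-(trimethylsilyl)propyne; 16 1-bromobut-2-yne
Product: 18 hepta-1,5-diyn-1-yl(trimethyl)silane, via lithio compound 17 (not isolated)
Conditions: n-BuLi, THF, −78 °C; then 16, −78 °C → rt
Reagents that add atoms: none
Why: Propargylic lithiation of the silyl alkyne and SN2 alkylation with the primary propargylic bromide form C9–C10; the silyl group steers reaction to the propargylic rather than the allenic terminus.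

Step 11
Reactants: 18 hepta-1,5-diyn-1-yl(trimethyl)silane
Product: 19 hepta-1,5-diyne
Conditions: K2CO3, MeOH, rt
Reagents that add atoms: none
Why: Base-catalysed protodesilylation of the alkynylsilane; the volatile diyne is carried forward as a concentrated solution.

Step 12
Reactants: 19 hepta-1,5-diyne
Product: 21 (E)-4-methylnon-3-en-7-yn-1-ol, via alkenylalane 20 (not isolated)
Conditions: Me3Al, Cp2ZrCl2, CH2Cl2, 0 °C → rt; solvent exchange to hexane/THF; n-BuLi, −78 °C; ethylene oxide, −78 °C → rt
Reagents that add atoms: trimethylaluminium C[Al](C)C; ethylene oxide C1CO1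
Why: Zirconium-catalysed syn-methylalumination (Negishi carboalumination) of the terminal alkyne places methyl at C8 and aluminium at C7, the internal alkyne reacting far more slowly; the derived alanate opens ethylene oxide with retention, which fixes the 7E olefin.

Step 13
Reactants: 21 (E)-4-methylnon-3-en-7-yn-1-ol
Product: 22 (E)-9-bromo-6-methylnon-6-en-2-yne
Conditions: CBr4, PPh3, CH2Cl2, 0 °C
Reagents that add atoms: carbon tetrabromide BrC(Br)(Br)Br
Why: Appel bromination of the primary alcohol under neutral conditions leaves olefin and alkyne untouched.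

Step 14
Reactants: 14 (3R)-3-chloro-4-[(2R,3S)-2-[(tert-butyldiphenylsilyloxy)methyl]-5-oxotetrahydrofuran-3-yl]butan-2-one; 22 (E)-9-bromo-6-methylnon-6-en-2-yne
Product: 24 (4S,5R)-5-[(tert-butyldiphenylsilyloxy)methyl]-4-[(2R,3S,6E)-2-chloro-3-hydroxy-3,7-dimethyldodec-6-en-10-yn-1-yl]dihydrofuran-2(3H)-one, via Grignard reagent 23 (not isolated)
Conditions: Mg, THF (22 → 23); then 14, THF, −78 °C; aq. NH4Cl at −78 °C
Reagents that add atoms: none
Why: Grignard addition to an α-chloro ketone under the Cornforth (polar Felkin–Anh) model: C5 attacks C4 anti to the C3–Cl bond and past the C3 hydrogen, so C3 sets C4 (4S); the activated ketone reacts well before the lactone at −78 °C.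

Step 15
Reactants: 24 (4S,5R)-5-[(tert-butyldiphenylsilyloxy)methyl]-4-[(2R,3S,6E)-2-chloro-3-hydroxy-3,7-dimethyldodec-6-en-10-yn-1-yl]dihydrofuran-2(3H)-one
Product: 25 (4R,5R)-5-[(tert-butyldiphenylsilyloxy)methyl]-4-{[(2S,3S)-3-methyl-3-[(E)-4-methylnon-3-en-7-yn-1-yl]oxiran-2-yl]methyl}dihydrofuran-2(3H)-one
Conditions: NaH, THF, 0 °C
Reagents that add atoms: none
Why: Intramolecular Williamson-type displacement of chloride by the tertiary alkoxide inverts C3 and gives the trans (3S,4S) epoxide; the non-nucleophilic base leaves the lactone closed.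

Step 16
Reactants: 25 (4R,5R)-5-[(tert-butyldiphenylsilyloxy)methyl]-4-{[(2S,3S)-3-methyl-3-[(E)-4-methylnon-3-en-7-yn-1-yl]oxiran-2-yl]methyl}dihydrofuran-2(3H)-one
Product: 26 (4R,5R)-5-(hydroxymethyl)-4-{[(2S,3S)-3-methyl-3-[(E)-4-methylnon-3-en-7-yn-1-yl]oxiran-2-yl]methyl}dihydrofuran-2(3H)-one
Conditions: TBAF, AcOH, THF, rt
Reagents that add atoms: none
Why: Fluoride cleavage of the silyl ether; acetic acid buffering keeps the liberated C13 alkoxide from opening the lactone or the epoxide.

Step 17
Reactants: 26 (4R,5R)-5-(hydroxymethyl)-4-{[(2S,3S)-3-methyl-3-[(E)-4-methylnon-3-en-7-yn-1-yl]oxiran-2-yl]methyl}dihydrofuran-2(3H)-one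
Product: 27 (2R,3R)-3-{[(2S,3S)-3-methyl-3-[(E)-4-methylnon-3-en-7-yn-1-yl]oxiran-2-yl]methyl}-5-oxotetrahydrofuran-2-carbaldehyde
Conditions: Dess–Martin periodinane, NaHCO3, CH2Cl2, 0 °C
Reagents that add atoms: none
Why: Neutral Dess–Martin oxidation gives the epimerizable α-acyloxy aldehyde without base; it is used directly in step 18.

Step 18
Reactants: 27 (2R,3R)-3-{[(2S,3S)-3-methyl-3-[(E)-4-methylnon-3-en-7-yn-1-yl]oxiran-2-yl]methyl}-5-oxotetrahydrofuran-2-carbaldehyde
Product: 28 (1R,3S,4S,13S,14R,7E,11E)-3,4-epoxy-13-(triethylsilyloxy)cembra-7,11-dien-16,14-olide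
Conditions: Ni(cod)2, IMes·HCl, KOt-Bu (catalyst preformed), Et3SiH, THF, rt, slow addition of 27 at high dilution
Reagents that add atoms: triethylsilane CC[SiH](CC)CC
Why: Zerovalent nickel bearing the compact carbene IMes (1,3-dimesitylimidazol-2-ylidene) binds the C11≡C12 alkyne and the C13 aldehyde and undergoes oxidative cyclization to an oxanickelacyclopentene in which the C12–C13 bond is formed; σ-bond metathesis with Et3SiH converts the Ni–O bond into the Si–O bond, and C–H reductive elimination at C11 releases 28 and the catalyst. The closest known reaction type is the nickel-catalysed reductive macrocyclization of ynals with a trialkylsilane and an N-heterocyclic carbene ligand. The 14-membered ring closes in the endo mode with respect to the alkyne: the aldehyde carbon bonds to the distal, methyl-bearing C12, so both alkyne carbons become ring members, whereas the exo mode would give a 13-membered ring with an exocyclic ethylidene group. A compact ligand favours C–C bond formation at the alkyne carbon with the smaller substituent (methyl), and the lower strain of the larger ring reinforces this. Syn delivery of C13 and hydrogen across the alkyne fixes the 11E geometry. The new stereocentre C13 is controlled by C14: the aldehyde reacts in the polar Felkin–Anh conformation with the C14–O bond anti to the incoming C12, giving the anti 13S,14R pair. Chemoselectivity for the aldehyde over the lactone and the hindered epoxide rests on the high electrophilicity of the α-acyloxy aldehyde, ring closure over oligomerization rests on slow addition at high dilution, and preforming the catalyst keeps free alkoxide away from C14.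

Step 19
Reactants: 28 (1R,3S,4S,13S,14R,7E,11E)-3,4-epoxy-13-(triethylsilyloxy)cembra-7,11-dien-16,14-olide
Product: 29 (1R,3S,4S,13S,14R,7E,11E)-17-(dimethylamino)-3,4-epoxy-13-(triethylsilyloxy)cembra-7,11-dien-16,14-olide (C15 epimers)
Conditions: LDA, THF, −78 °C; CH2=NMe2+ I−, −78 °C → rt
Reagents that add atoms: N,N-dimethylmethyleneiminium iodide (Eschenmoser's salt) C=[N+](C)C.[I-]
Why: Mannich reaction of the lactone lithium enolate, the only acidic site, forms C15–C17; the C15 configuration does not matter because the centre becomes trigonal in step 20.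

Step 20
Reactants: 29 (1R,3S,4S,13S,14R,7E,11E)-17-(dimethylamino)-3,4-epoxy-13-(triethylsilyloxy)cembra-7,11-dien-16,14-olide
Product: 31 (1R,3S,4S,13S,14R,7E,11E)-3,4-epoxy-13-(triethylsilyloxy)cembra-7,11,15(17)-trien-16,14-olide, via ammonium iodide 30 (not isolated)
Conditions: MeI, MeOH/CH2Cl2, rt; then aq. NaHCO3, rt
Reagents that add atoms: none
Why: N-Methylation and mild base-induced β-elimination of trimethylamine (Hofmann-type) reveal the α-methylene lactone without touching epoxide or silyl ether.

Step 21
Reactants: 31 (1R,3S,4S,13S,14R,7E,11E)-3,4-epoxy-13-(triethylsilyloxy)cembra-7,11,15(17)-trien-16,14-olide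
Product: 32 (1R,3S,4S,13S,14R,7E,11E)-3,4-epoxy-13-hydroxycembra-7,11,15(17)-trien-16,14-olide
Conditions: HF·pyridine, pyridine, THF, 0 °C
Reagents that add atoms: none
Why: Buffered HF·pyridine cleaves the secondary triethylsilyl ether; excess pyridine protects the trisubstituted epoxide, and the non-basic medium avoids conjugate addition to the enoate.

Step 22
Reactants: 32 (1R,3S,4S,13S,14R,7E,11E)-3,4-epoxy-13-hydroxycembra-7,11,15(17)-trien-16,14-olide
Product: 33 (1R,3S,4S,13S,14R,7E,11E)-13-acetoxy-3,4-epoxycembra-7,11,15(17)-trien-16,14-olide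
Conditions: Ac2O, pyridine, DMAP (cat.), CH2Cl2, 0 °C
Reagents that add atoms: acetic anhydride CC(=O)OC(C)=O
Why: Standard acylation of the secondary allylic alcohol with retention at C13.

Step 23
Reactants: 33 (1R,3S,4S,13S,14R,7E,11E)-13-acetoxy-3,4-epoxycembra-7,11,15(17)-trien-16,14-olide
Product: 34 (1R,3S,4S,7S,13S,14R,11E)-13-acetoxy-3,4-epoxy-7-hydroperoxycembra-8(19),11,15(17)-trien-16,14-olide
Conditions: O2, hν (visible), tetraphenylporphyrin (cat.), CH2Cl2, −20 °C
Reagents that add atoms: dioxygen O=O
Why: Schenck ene reaction of singlet oxygen at the electron-rich C7=C8 olefin (C11=C12 is deactivated by the allylic acetate and the enoate is electron-poor); hydrogen is abstracted from C19 on the more crowded side of the olefin, and C7 is set by attack on the exposed face of the macrocycle.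

## Compound list

1 | D-glutamic acid, (R)-2-aminopentanedioic acid | N[C@H](CCC(=O)O)C(=O)O | starting material
2 | (R)-5-oxotetrahydrofuran-2-carboxylic acid | O=C(O)[C@@H]1OC(=O)CC1 | intermediate
3 | (R)-5-(hydroxymethyl)dihydrofuran-2(3H)-one | OC[C@@H]1OC(=O)CC1 | intermediate
4 | (R)-5-[(tert-butyldiphenylsilyloxy)methyl]dihydrofuran-2(3H)-one | CC(C)(C)[Si](c1ccccc1)(c1ccccc1)OC[C@@H]1OC(=O)CC1 | intermediate
5 | (5R)-5-[(tert-butyldiphenylsilyloxy)methyl]-3-(phenylselanyl)dihydrofuran-2(3H)-one (C3 epimers) | CC(C)(C)[Si](c1ccccc1)(c1ccccc1)OC[C@@H]1OC(=O)C([Se]c2ccccc2)C1 | intermediate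
6 | (R)-5-[(tert-butyldiphenylsilyloxy)methyl]furan-2(5H)-one | CC(C)(C)[Si](c1ccccc1)(c1ccccc1)OC[C@@H]1OC(=O)C=C1 | intermediate
7 | 2-(2-bromoethyl)-1,3-dioxolane | BrCCC1OCCO1 | starting material
8 | [2-(1,3-dioxolan-2-yl)ethyl]magnesium bromide | Br[Mg]CCC1OCCO1 | intermediate
9 | tert-butyl{[(2R,3R)-3-[2-(1,3-dioxolan-2-yl)ethyl]-5-(trimethylsilyloxy)-2,3-dihydrofuran-2-yl]methoxy}diphenylsilane | CC(C)(C)[Si](c1ccccc1)(c1ccccc1)OC[C@@H]1OC(O[Si](C)(C)C)=C[C@H]1CCC2OCCO2 | intermediate
10 | (4R,5R)-5-[(tert-butyldiphenylsilyloxy)methyl]-4-[2-(1,3-dioxolan-2-yl)ethyl]dihydrofuran-2(3H)-one | CC(C)(C)[Si](c1ccccc1)(c1ccccc1)OC[C@@H]1OC(=O)C[C@H]1CCC2OCCO2 | intermediate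
11 | 3-[(2R,3R)-2-[(tert-butyldiphenylsilyloxy)methyl]-5-oxotetrahydrofuran-3-yl]propanal | CC(C)(C)[Si](c1ccccc1)(c1ccccc1)OC[C@@H]1OC(=O)C[C@H]1CCC=O | intermediate
12 | (2R)-2-chloro-3-[(2R,3S)-2-[(tert-butyldiphenylsilyloxy)methyl]-5-oxotetrahydrofuran-3-yl]propanal | CC(C)(C)[Si](c1ccccc1)(c1ccccc1)OC[C@@H]1OC(=O)C[C@H]1C[C@@H](Cl)C=O | intermediate
13 | (3R)-3-chloro-4-[(2R,3S)-2-[(tert-butyldiphenylsilyloxy)methyl]-5-oxotetrahydrofuran-3-yl]butan-2-ol (carbinol epimers) | CC(C)(C)[Si](c1ccccc1)(c1ccccc1)OC[C@@H]1OC(=O)C[C@H]1C[C@@H](Cl)C(C)O | intermediate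
14 | (3R)-3-chloro-4-[(2R,3S)-2-[(tert-butyldiphenylsilyloxy)methyl]-5-oxotetrahydrofuran-3-yl]butan-2-one | CC(C)(C)[Si](c1ccccc1)(c1ccccc1)OC[C@@H]1OC(=O)C[C@H]1C[C@@H](Cl)C(C)=O | intermediate
15 | 1-(trimethylsilyl)propyne | CC#C[Si](C)(C)C | starting material
16 | 1-bromobut-2-yne | CC#CCBr | starting material
17 | [3-(trimethylsilyl)prop-2-yn-1-yl]lithium | [Li]CC#C[Si](C)(C)C | intermediate
18 | hepta-1,5-diyn-1-yl(trimethyl)silane | CC#CCCC#C[Si](C)(C)C | intermediate
19 | hepta-1,5-diyne | CC#CCCC#C | intermediate
20 | dimethyl[(E)-2-methylhept-1-en-5-yn-1-yl]alane | C[Al](C)/C=C(\C)CCC#CC | intermediate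
21 | (E)-4-methylnon-3-en-7-yn-1-ol | OCC/C=C(\C)CCC#CC | intermediate
22 | (E)-9-bromo-6-methylnon-6-en-2-yne | BrCC/C=C(\C)CCC#CC | intermediate
23 | [(E)-4-methylnon-3-en-7-yn-1-yl]magnesium bromide | Br[Mg]CC/C=C(\C)CCC#CC | intermediate
24 | (4S,5R)-5-[(tert-butyldiphenylsilyloxy)methyl]-4-[(2R,3S,6E)-2-chloro-3-hydroxy-3,7-dimethyldodec-6-en-10-yn-1-yl]dihydrofuran-2(3H)-one | CC(C)(C)[Si](c1ccccc1)(c1ccccc1)OC[C@@H]1OC(=O)C[C@H]1C[C@@H](Cl)[C@@](C)(O)CC/C=C(\C)CCC#CC | intermediate
25 | (4R,5R)-5-[(tert-butyldiphenylsilyloxy)methyl]-4-{[(2S,3S)-3-methyl-3-[(E)-4-methylnon-3-en-7-yn-1-yl]oxiran-2-yl]methyl}dihydrofuran-2(3H)-one | CC(C)(C)[Si](c1ccccc1)(c1ccccc1)OC[C@@H]1OC(=O)C[C@H]1C[C@@H]1O[C@@]1(C)CC/C=C(\C)CCC#CC | intermediate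
26 | (4R,5R)-5-(hydroxymethyl)-4-{[(2S,3S)-3-methyl-3-[(E)-4-methylnon-3-en-7-yn-1-yl]oxiran-2-yl]methyl}dihydrofuran-2(3H)-one | OC[C@@H]1OC(=O)C[C@H]1C[C@@H]1O[C@@]1(C)CC/C=C(\C)CCC#CC | intermediate
27 | (2R,3R)-3-{[(2S,3S)-3-methyl-3-[(E)-4-methylnon-3-en-7-yn-1-yl]oxiran-2-yl]methyl}-5-oxotetrahydrofuran-2-carbaldehyde (seco ynal) | O=C[C@@H]1OC(=O)C[C@H]1C[C@@H]1O[C@@]1(C)CC/C=C(\C)CCC#CC | intermediate
28 | (1R,3S,4S,13S,14R,7E,11E)-3,4-epoxy-13-(triethylsilyloxy)cembra-7,11-dien-16,14-olide | C1/C=C(\C)[C@H](O[Si](CC)(CC)CC)[C@@H]2OC(=O)C[C@H]2C[C@@H]2O[C@@]2(C)CC/C=C(\C)C1 | intermediate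
29 | (1R,3S,4S,13S,14R,7E,11E)-17-(dimethylamino)-3,4-epoxy-13-(triethylsilyloxy)cembra-7,11-dien-16,14-olide (C15 epimers) | C1/C=C(\C)[C@H](O[Si](CC)(CC)CC)[C@@H]2OC(=O)C(CN(C)C)[C@H]2C[C@@H]2O[C@@]2(C)CC/C=C(\C)C1 | intermediate
30 | 17-(trimethylammonio) analogue of 29, iodide salt (C15 epimers) | C1/C=C(\C)[C@H](O[Si](CC)(CC)CC)[C@@H]2OC(=O)C(C[N+](C)(C)C)[C@H]2C[C@@H]2O[C@@]2(C)CC/C=C(\C)C1.[I-] | intermediate
31 | (1R,3S,4S,13S,14R,7E,11E)-3,4-epoxy-13-(triethylsilyloxy)cembra-7,11,15(17)-trien-16,14-olide | C1/C=C(\C)[C@H](O[Si](CC)(CC)CC)[C@@H]2OC(=O)C(=C)[C@H]2C[C@@H]2O[C@@]2(C)CC/C=C(\C)C1 | intermediate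
32 | (1R,3S,4S,13S,14R,7E,11E)-3,4-epoxy-13-hydroxycembra-7,11,15(17)-trien-16,14-olide | C1/C=C(\C)[C@H](O)[C@@H]2OC(=O)C(=C)[C@H]2C[C@@H]2O[C@@]2(C)CC/C=C(\C)C1 | intermediate
33 | (1R,3S,4S,13S,14R,7E,11E)-13-acetoxy-3,4-epoxycembra-7,11,15(17)-trien-16,14-olide | C1/C=C(\C)[C@H](OC(C)=O)[C@@H]2OC(=O)C(=C)[C@H]2C[C@@H]2O[C@@]2(C)CC/C=C(\C)C1 | intermediate
34 | (1R,3S,4S,7S,13S,14R,11E)-13-acetoxy-3,4-epoxy-7-hydroperoxycembra-8(19),11,15(17)-trien-16,14-olide (CNP0166375.1) | C=C1CC/C=C(\C)[C@H](OC(C)=O)[C@@H]2OC(=O)C(=C)[C@H]2C[C@@H]2O[C@@]2(C)CC[C@@H]1OO | target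

## Step count and risk

Total step count: 23. Longest linear sequence: 19 steps (steps 1–9 and 14–23, from D-glutamic acid). The enyne half takes 4 steps (10–13).

**Step 18 (key step).** The most likely failures are intermolecular reductive coupling and oligomerization competing with ring closure, leakage into the exo regiochemistry, and erosion of the C13 selectivity, because the conformational demands of the forming 14-membered ring can override the Felkin–Anh preference of the aldehyde. Base-mediated epimerization of the α-acyloxy aldehyde at C14 is a further hazard.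

Fallback (sets out from 27, returns at 28): the ring is closed at C11–C12 by alkyne metathesis. 1-Propynylmagnesium bromide is added to 27 at −78 °C, with the same Felkin–Anh sense but in an acyclic setting, to give the propargylic alcohol F1. Silylation (TESCl, imidazole) gives the diyne silyl ether F2. Ring-closing alkyne metathesis with Mo(≡CC6H4OMe-4)(OSiPh3)3 (toluene, 5 Å molecular sieves) expels but-2-yne and gives the cycloalkyne F3. Desilylation (HF·pyridine, pyridine) gives the cycloalkynol F4. Hydroxyl-directed trans-hydrostannation ([Cp*RuCl]4, Bu3SnH, CH2Cl2) places tin at C12 in the alkenylstannane F5. Methyl-for-tin exchange (MeI, Pd(PPh3)4, copper thiophene-2-carboxylate Cu(O2CC4H3S), [Bu4N][Ph2PO2], DMF) gives the allylic alcohol F6, which is silylated (TESCl, imidazole) to 28.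

**Step 23.** The most likely failures are competing hydrogen abstraction from C6 (a tertiary C8 hydroperoxide with a shifted olefin), partial attack at C11=C12, and poor facial selectivity at C7, since only the ring conformation distinguishes the two faces.

Fallback (sets out from 33, returns at 34): the oxygen is introduced by an ionic path. Ene-type allylic chlorination (NCS, catalytic PhSeCl, CH2Cl2) is expected to attack the same electron-rich olefin, with chlorine at C7 and loss of a C19 proton, giving the allylic chloride F7. Silver-assisted perhydrolysis (AgOTf, ethereal H2O2, 0 °C) would convert it into 34. This changes the origin of the regiochemistry but is not expected to improve the facial bias, so C7 epimers would have to be separated.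

**Step 14.** The most likely failures are enolization of the α-chloro ketone by the basic alkyl Grignard reagent (loss of the C3 configuration, recovered ketone), attack on the lactone, and incomplete Cornforth facial selectivity.

Fallback (sets out from 14, returns at 25): the C4–C5 bond is made with a less basic, more reactive nucleophile and the chain is completed by cross-coupling at C6–C7. Vinylmagnesium bromide is added to 14 (THF, −78 °C, same Cornforth sense) to give the vinyl chlorohydrin F8, which NaH closes to the vinyl epoxide F9. Hydroboration with 9-BBN places boron at C6 (alkylborane F10, not isolated). Suzuki–Miyaura coupling (Pd(dppf)Cl2, AsPh3, Cs2CO3, DMF/H2O, rt) with the vinyl iodide F11 then delivers 25. F11 is obtained from alane 20 by iodinolysis (I2, THF, −30 °C) in place of the ethylene oxide trapping.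

**Step 12.** The most likely failures are incomplete discrimination between the terminal and the internal alkyne in the methylalumination and sluggish opening of ethylene oxide by the alanate.

Fallback (sets out from 16, returns at 22): the olefin is made by the Julia olefin synthesis. Ethyl acetoacetate is alkylated with 16 (NaOEt, EtOH) to the keto ester F12, which is hydrolysed and decarboxylated (aq. NaOH; then H3O+, heat) to the ketone F13. Addition of cyclopropylmagnesium bromide gives the cyclopropyl carbinol F14, and cyclopropylcarbinyl-to-homoallyl rearrangement with cold 48% aq. HBr gives 22. Geometric control is weaker on this path, and the minor Z isomer would have to be removed by argentation chromatography.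

## Further compounds

F1 | step 18 | (4R,5R)-5-[(1S)-1-hydroxybut-2-yn-1-yl]-4-{[(2S,3S)-3-methyl-3-[(E)-4-methylnon-3-en-7-yn-1-yl]oxiran-2-yl]methyl}dihydrofuran-2(3H)-one | CC#C[C@H](O)[C@@H]1OC(=O)C[C@H]1C[C@@H]1O[C@@]1(C)CC/C=C(\C)CCC#CC
F2 | step 18 | triethylsilyl ether of F1 (identical with A4) | CC#C[C@H](O[Si](CC)(CC)CC)[C@@H]1OC(=O)C[C@H]1C[C@@H]1O[C@@]1(C)CC/C=C(\C)CCC#CC
F3 | step 18 | (1R,3S,4S,13S,14R,7E)-3,4-epoxy-13-(triethylsilyloxy)-20-norcembr-7-en-11-yn-16,14-olide | C1C#C[C@H](O[Si](CC)(CC)CC)[C@@H]2OC(=O)C[C@H]2C[C@@H]2O[C@@]2(C)CC/C=C(\C)C1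
F4 | step 18 | (1R,3S,4S,13S,14R,7E)-3,4-epoxy-13-hydroxy-20-norcembr-7-en-11-yn-16,14-olide | C1C#C[C@H](O)[C@@H]2OC(=O)C[C@H]2C[C@@H]2O[C@@]2(C)CC/C=C(\C)C1
F5 | step 18 | (1R,3S,4S,13R,14R,7E,11Z)-3,4-epoxy-13-hydroxy-12-(tributylstannyl)-20-norcembra-7,11-dien-16,14-olide | C1/C=C(\[Sn](CCCC)(CCCC)CCCC)[C@H](O)[C@@H]2OC(=O)C[C@H]2C[C@@H]2O[C@@]2(C)CC/C=C(\C)C1
F6 | step 18 | (1R,3S,4S,13S,14R,7E,11E)-3,4-epoxy-13-hydroxycembra-7,11-dien-16,14-olide | C1/C=C(\C)[C@H](O)[C@@H]2OC(=O)C[C@H]2C[C@@H]2O[C@@]2(C)CC/C=C(\C)C1
F7 | step 23 | (1R,3S,4S,13S,14R,11E)-13-acetoxy-7-chloro-3,4-epoxycembra-8(19),11,15(17)-trien-16,14-olide (C7 epimers) | C=C1CC/C=C(\C)[C@H](OC(C)=O)[C@@H]2OC(=O)C(=C)[C@H]2C[C@@H]2O[C@@]2(C)CCC1Cl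
F8 | step 14 | (4S,5R)-5-[(tert-butyldiphenylsilyloxy)methyl]-4-[(2R,3S)-2-chloro-3-hydroxy-3-methylpent-4-en-1-yl]dihydrofuran-2(3H)-one | CC(C)(C)[Si](c1ccccc1)(c1ccccc1)OC[C@@H]1OC(=O)C[C@H]1C[C@@H](Cl)[C@@](C)(O)C=C
F9 | step 14 | (4R,5R)-5-[(tert-butyldiphenylsilyloxy)methyl]-4-{[(2S,3S)-3-methyl-3-vinyloxiran-2-yl]methyl}dihydrofuran-2(3H)-one | CC(C)(C)[Si](c1ccccc1)(c1ccccc1)OC[C@@H]1OC(=O)C[C@H]1C[C@@H]1O[C@@]1(C)C=C
F10 | step 14 | 9-BBN adduct of F9 with boron at C6 (B-alkyl-9-borabicyclo[3.3.1]nonane) | CC(C)(C)[Si](c1ccccc1)(c1ccccc1)OC[C@@H]1OC(=O)C[C@H]1C[C@@H]1O[C@@]1(C)CCB1C2CCCC1CCC2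
F11 | step 14 | (E)-1-iodo-2-methylhept-1-en-5-yne | I/C=C(\C)CCC#CC
F12 | step 12 | ethyl 2-acetylhex-4-ynoate | CCOC(=O)C(CC#CC)C(C)=O
F13 | step 12 | hept-5-yn-2-one | CC(=O)CCC#CC
F14 | step 12 | 2-cyclopropylhept-5-yn-2-ol | CC#CCCC(C)(O)C1CC1
A1 | alternative 1 | (R)-5-[(trityloxy)methyl]furan-2(5H)-one | C(c1ccccc1)(c1ccccc1)(c1ccccc1)OC[C@@H]1OC(=O)C=C1
A2 | alternative 1 | (3S,4R,5R)-3-(hydroxymethyl)-5-[(trityloxy)methyl]-4-vinyldihydrofuran-2(3H)-one (all-trans) | C(c1ccccc1)(c1ccccc1)(c1ccccc1)OC[C@@H]1OC(=O)[C@H](CO)[C@H]1C=C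
A3 | alternative 2 | (3R)-3-chloro-4-[(2R,3S)-5-oxo-2-[(1S)-1-(triethylsilyloxy)but-2-yn-1-yl]tetrahydrofuran-3-yl]butan-2-one | CC#C[C@H](O[Si](CC)(CC)CC)[C@@H]1OC(=O)C[C@H]1C[C@@H](Cl)C(C)=O
A4 | alternative 2 | (4R,5R)-4-{[(2S,3S)-3-methyl-3-[(E)-4-methylnon-3-en-7-yn-1-yl]oxiran-2-yl]methyl}-5-[(1S)-1-(triethylsilyloxy)but-2-yn-1-yl]dihydrofuran-2(3H)-one (epoxy diyne) | CC#C[C@H](O[Si](CC)(CC)CC)[C@@H]1OC(=O)C[C@H]1C[C@@H]1O[C@@]1(C)CC/C=C(\C)CCC#CC
A5 | alternative 3 | (1R,13S,14R,3E,7E,11E)-13-acetoxycembra-3,7,11,15(17)-tetraen-16,14-olide | C1/C=C(\C)[C@H](OC(C)=O)[C@@H]2OC(=O)C(=C)[C@H]2C/C=C(\C)CC/C=C(\C)C1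
A6 | alternative 3 | (1R,3S,4S,13S,14R,7E,11E)-13-acetoxy-3,4-epoxycembra-7,11,15(17)-trien-16,14-olide (identical with 33) | C1/C=C(\C)[C@H](OC(C)=O)[C@@H]2OC(=O)C(=C)[C@H]2C[C@@H]2O[C@@]2(C)CC/C=C(\C)C1
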